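**Plan**
Retrosynthesis: first the four O-protecting groups are taken off; then ring C is cut at C2–C3, with C2 traced back to the O–CH2–O carbon of a MOM ether on O1; then the ring A–C4 bond; last the C3'–prenyl and C5'–(1,1-dimethylallyl) bonds, each traced to an O-allyl ether.
Enabling feature: C2 is a lone CH between O1 and C3. In the open-chain diazo ketone, O1 already carries a CH2 (the acetal carbon of an ortho MOM ether of ring A) in a 1,6-relationship to C3, so a carbene at C3 can take that C–H bond and close ring C.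
Forward: ring B is built first by two Claisen shifts in one heating programme (O2' tertiary allyl ether to C3', then O4' prenyl ether to C5'), then silylated and converted to a Weinreb amide.
Lithiated tris-MOM phloroglucinol (ring A) is acylated to the deoxybenzoin; diazo transfer follows; ring C closes last by rhodium carbene insertion and loss of methanol; MOM and silyl groups are then removed.
Stereochemistry: the target has no stereocentre and no stereogenic double bond; the two centres of the insertion product disappear on elimination.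

Key step: step 11

Assumption: 3-chloro-3-methylbut-1-yne (the chloride of 2-methylbut-3-yn-2-ol) is bought as such. Ring B positions carry primed numbers, C1' being the carbon that ends up bonded to C3.

**Step 1**
Reactants: 1 2,4-dihydroxyphenylacetic acid
Product: 2 methyl 2-(2,4-dihydroxyphenyl)acetate
Conditions: MeOH, H2SO4 (cat.), reflux
Reagents that add atoms: methanol, CO
Why: Fischer esterification leaves the phenols untouched, and any benzofuranone lactone that forms is reopened by the excess methanol.

**Step 2**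
Reactants: 2 methyl 2-(2,4-dihydroxyphenyl)acetate; 3 prenyl bromide (1-bromo-3-methylbut-2-ene)
Product: 4 methyl 2-[2-hydroxy-4-(3-methylbut-2-enyloxy)phenyl]acetate
Conditions: 3 (1.0 equiv), K2CO3, acetone, rt
Reagents that add atoms: prenyl bromide (3), CC(C)=CCBr
Why: Williamson ether synthesis should favour the 4-OH, which is less hindered and not hydrogen-bonded to the ester, and one equivalent of bromide limits double alkylation, the minor 2-O isomer and bis-ether being removed by chromatography.

**Step 3**
Reactants: 4 methyl 2-[2-hydroxy-4-(3-methylbut-2-enyloxy)phenyl]acetate; 5 3-chloro-3-methylbut-1-yne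
Product: 6 methyl 2-[2-(2-methylbut-3-yn-2-yloxy)-4-(3-methylbut-2-enyloxy)phenyl]acetate
Conditions: 5 (1.5 equiv), DBU, CuCl2·2H2O (1 mol %), MeCN, 0 °C to rt
Reagents that add atoms: 3-chloro-3-methylbut-1-yne (5), CC(C)(Cl)C#C
Why: copper-catalysed propargylic substitution (through a copper acetylide/allenylidene) is the standard way to make tertiary aryl propargyl ethers under mild base, and only one OH is left to react.

**Step 4**
Reactants: 6 methyl 2-[2-(2-methylbut-3-yn-2-yloxy)-4-(3-methylbut-2-enyloxy)phenyl]acetate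
Product: 7 methyl 2-[2-(2-methylbut-3-en-2-yloxy)-4-(3-methylbut-2-enyloxy)phenyl]acetate
Conditions: H2 (1 atm), Pd/CaCO3 poisoned with Pb(OAc)2, quinoline, EtOAc, rt
Reagents that add atoms: none
Why: Lindlar semihydrogenation stops at the alkene and does not touch the trisubstituted prenyl double bond, and the heat-sensitive tertiary allyl ether is carried on without warming.

**Step 5**
Reactants: 7 methyl 2-[2-(2-methylbut-3-en-2-yloxy)-4-(3-methylbut-2-enyloxy)phenyl]acetate
Product: 10 methyl 2-[2,4-dihydroxy-5-(2-methylbut-3-en-2-yl)-3-(3-methylbut-2-enyl)phenyl]acetate, via mono-rearranged butanoate 8 (not isolated), via bis-butanoate 9 (not isolated)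
Conditions: (n-PrCO)2O, PhNEt2, 130 °C then 195 °C; cool; K2CO3, MeOH, rt
Reagents that add atoms: none
Why: two aromatic Claisen rearrangements run in sequence, the tertiary allyl ether on O2' shifting first at the lower temperature to C3' (its only free ortho position) to give the prenyl group and the prenyl ether on O4' then shifting to C5' (by then its only free ortho position) to give the 1,1-dimethylallyl group, while butanoic anhydride acylates each phenol as it appears and so blocks lactonisation, chroman formation and abnormal Claisen rearrangement before methanolysis frees both phenols.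

**Step 6**
Reactants: 10 methyl 2-[2,4-dihydroxy-5-(2-methylbut-3-en-2-yl)-3-(3-methylbut-2-enyl)phenyl]acetate
Product: 11 methyl 2-[2,4-bis(tert-butyldimethylsilyloxy)-5-(2-methylbut-3-en-2-yl)-3-(3-methylbut-2-enyl)phenyl]acetate
Conditions: TBSOTf (3 equiv), 2,6-lutidine, CH2Cl2, 0 °C to rt
Reagents that add atoms: tert-butyldimethylsilyl trifluoromethanesulfonate, CC(C)(C)[Si](C)(C)OS(=O)(=O)C(F)(F)F
Why: O-silylation with the silyl triflate and a hindered pyridine base is forceful enough for the flanked 4'-OH, and silyl ethers are chosen because they place no O–C–H bond near the later carbene.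

**Step 7**
Reactants: 11 methyl 2-[2,4-bis(tert-butyldimethylsilyloxy)-5-(2-methylbut-3-en-2-yl)-3-(3-methylbut-2-enyl)phenyl]acetate
Product: 12 2-[2,4-bis(tert-butyldimethylsilyloxy)-5-(2-methylbut-3-en-2-yl)-3-(3-methylbut-2-enyl)phenyl]-N-methoxy-N-methylacetamide
Conditions: MeNH(OMe)·HCl, i-PrMgCl, THF, −20 °C to 0 °C
Reagents that add atoms: N,O-dimethylhydroxylamine hydrochloride, CNOC.Cl
Why: Weinreb amidation of a methyl ester with the chloromagnesium amide is fast at low temperature, where aryl silyl ethers and the alkenes are inert.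

**Step 8**
Reactants: 13 phloroglucinol
Product: 14 1,3,5-tris(methoxymethoxy)benzene
Conditions: MOMCl (4 equiv), i-Pr2NEt, DMF, 0 °C to rt
Reagents that add atoms: chloromethyl methyl ether, COCCl
Why: threefold O-alkylation of the phenol with the reactive α-chloro ether (Williamson-type) gives the symmetrical tris-acetal, which carries both the later C2 carbon and the directing groups for lithiation.

**Step 9**
Reactants: 14 1,3,5-tris(methoxymethoxy)benzene; 12 2-[2,4-bis(tert-butyldimethylsilyloxy)-5-(2-methylbut-3-en-2-yl)-3-(3-methylbut-2-enyl)phenyl]-N-methoxy-N-methylacetamide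
Product: 16 2-[2,4-bis(tert-butyldimethylsilyloxy)-5-(2-methylbut-3-en-2-yl)-3-(3-methylbut-2-enyl)phenyl]-1-[2,4,6-tris(methoxymethoxy)phenyl]ethanone, via aryllithium 15 (not isolated)
Conditions: 14 (2 equiv), n-BuLi, THF, 0 °C; then 12, −78 °C to 0 °C; aq NH4Cl
Reagents that add atoms: none
Why: directed ortho-lithiation between two MOM ethers followed by Weinreb ketone synthesis, the chelated tetrahedral intermediate holding until work-up so that no second addition occurs.

**Step 10**
Reactants: 16 2-[2,4-bis(tert-butyldimethylsilyloxy)-5-(2-methylbut-3-en-2-yl)-3-(3-methylbut-2-enyl)phenyl]-1-[2,4,6-tris(methoxymethoxy)phenyl]ethanone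
Product: 17 2-diazo-2-[2,4-bis(tert-butyldimethylsilyloxy)-5-(2-methylbut-3-en-2-yl)-3-(3-methylbut-2-enyl)phenyl]-1-[2,4,6-tris(methoxymethoxy)phenyl]ethanone
Conditions: 4-acetamidobenzenesulfonyl azide, DBU, dry MeCN, 0 °C to rt
Reagents that add atoms: 4-acetamidobenzenesulfonyl azide, CC(=O)Nc1ccc(cc1)S(=O)(=O)N=[N+]=[N-]
Why: Regitz diazo transfer works directly on benzyl aryl ketones because the methylene is activated by both the carbonyl and the aryl ring, and dry conditions protect the aryl silyl ethers from the amidine base.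

**Step 11**
Reactants: 17 2-diazo-2-[2,4-bis(tert-butyldimethylsilyloxy)-5-(2-methylbut-3-en-2-yl)-3-(3-methylbut-2-enyl)phenyl]-1-[2,4,6-tris(methoxymethoxy)phenyl]ethanone
Product: 19 3-[2,4-bis(tert-butyldimethylsilyloxy)-5-(2-methylbut-3-en-2-yl)-3-(3-methylbut-2-enyl)phenyl]-5,7-bis(methoxymethoxy)chromen-4-one, via 2-methoxyisoflavanone 18 (not isolated)
Conditions: Rh2(O2CCPh3)4 (1 mol %), CH2Cl2, 4 Å MS, rt, slow addition of 17; then PPTS (10 mol %), 40 °C
Reagents that add atoms: none
Why: Proposed new method: loss of N2 from 17 on the dirhodium core gives an electrophilic donor–acceptor carbene at C3 (ring B as donor, the ketone as acceptor) that inserts, through a concerted three-centre transition state with hydride-transfer character, into a C–H bond of the O–CH2–O carbon of an ortho MOM ether, forming C2–C3 and giving the 2-methoxyisoflavanone 18, an acetal with an acidic C3–H that loses methanol under the pyridinium salt (oxocarbenium ion at C2, then loss of H3) to give the conjugated chromone 19. The closest known reaction type is the dirhodium-catalysed intramolecular C–H insertion of aryl diazo ketones and esters into C–H bonds next to an ether oxygen, the established route to 2,3-dihydrobenzofurans and chroman-4-ones. Ring C closes by 1,6-insertion through a six-membered transition state (C3, C4, C4a, C8a, O1, C2); a five-membered alternative on ring A does not exist because the fifth atom is O1 itself. The two stereocentres of 18 (C2 and C3) form without control and need none, since both become trigonal when methanol leaves. The step needs chemoselectivity for insertion over attack of the carbene on the O1 lone pair (oxonium ylide, then 1,2-shift to a benzofuran-3-one), over Wolff rearrangement and over reaction at ring B; the acetal C–H bond activated by two oxygens, the tempered donor–acceptor carbene and the bulky triphenylacetate ligands favour insertion, the equivalence of the two ortho MOM groups on ring A removes any regiochemical question, and the silyl ethers on ring B leave no O–CH bond within reach of C3 (a MOM ether at O2' would invite a five-membered insertion).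

**Step 12**
Reactants: 19 3-[2,4-bis(tert-butyldimethylsilyloxy)-5-(2-methylbut-3-en-2-yl)-3-(3-methylbut-2-enyl)phenyl]-5,7-bis(methoxymethoxy)chromen-4-one
Product: 20 3-[2,4-bis(tert-butyldimethylsilyloxy)-5-(2-methylbut-3-en-2-yl)-3-(3-methylbut-2-enyl)phenyl]-5,7-dihydroxychromen-4-one
Conditions: 3 M aq HCl, MeOH–THF, 40 °C
Reagents that add atoms: none
Why: acid-catalysed acetal exchange with methanol removes both MOM ethers (the one peri to the carbonyl first), while the two flanked aryl silyl ethers should solvolyse far more slowly and, while in place, keep the ring B oxygens from cyclising onto the prenyl and dimethylallyl groups.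

**Step 13**
Reactants: 20 3-[2,4-bis(tert-butyldimethylsilyloxy)-5-(2-methylbut-3-en-2-yl)-3-(3-methylbut-2-enyl)phenyl]-5,7-dihydroxychromen-4-one
Product: 21 target
Conditions: Bu4NF, AcOH, THF, 0 °C to rt
Reagents that add atoms: none
Why: fluoride-mediated desilylation of aryl silyl ethers is driven by the Si–F bond and the good phenoxide leaving group, and the acetic acid buffer keeps the chromone and the free phenols away from strongly basic conditions.

**Compound list**
1 | 2,4-dihydroxyphenylacetic acid | O=C(O)Cc1ccc(O)cc1O | starting material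
2 | methyl 2-(2,4-dihydroxyphenyl)acetate | COC(=O)Cc1ccc(O)cc1O | intermediate
3 | prenyl bromide (1-bromo-3-methylbut-2-ene) | CC(C)=CCBr | starting material
4 | methyl 2-[2-hydroxy-4-(3-methylbut-2-enyloxy)phenyl]acetate | COC(=O)Cc1ccc(OCC=C(C)C)cc1O | intermediate
5 | 3-chloro-3-methylbut-1-yne | CC(C)(Cl)C#C | starting material
6 | methyl 2-[2-(2-methylbut-3-yn-2-yloxy)-4-(3-methylbut-2-enyloxy)phenyl]acetate | COC(=O)Cc1ccc(OCC=C(C)C)cc1OC(C)(C)C#C | intermediate
7 | methyl 2-[2-(2-methylbut-3-en-2-yloxy)-4-(3-methylbut-2-enyloxy)phenyl]acetate | COC(=O)Cc1ccc(OCC=C(C)C)cc1OC(C)(C)C=C | intermediate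
8 | methyl 2-[2-butanoyloxy-3-(3-methylbut-2-enyl)-4-(3-methylbut-2-enyloxy)phenyl]acetate (not isolated) | COC(=O)Cc1ccc(OCC=C(C)C)c(CC=C(C)C)c1OC(=O)CCC | intermediate
9 | methyl 2-[2,4-bis(butanoyloxy)-5-(2-methylbut-3-en-2-yl)-3-(3-methylbut-2-enyl)phenyl]acetate (not isolated) | COC(=O)Cc1cc(C(C)(C)C=C)c(OC(=O)CCC)c(CC=C(C)C)c1OC(=O)CCC | intermediate
10 | methyl 2-[2,4-dihydroxy-5-(2-methylbut-3-en-2-yl)-3-(3-methylbut-2-enyl)phenyl]acetate | COC(=O)Cc1cc(C(C)(C)C=C)c(O)c(CC=C(C)C)c1O | intermediate
11 | methyl 2-[2,4-bis(tert-butyldimethylsilyloxy)-5-(2-methylbut-3-en-2-yl)-3-(3-methylbut-2-enyl)phenyl]acetate | COC(=O)Cc1cc(C(C)(C)C=C)c(O[Si](C)(C)C(C)(C)C)c(CC=C(C)C)c1O[Si](C)(C)C(C)(C)C | intermediate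
12 | 2-[2,4-bis(tert-butyldimethylsilyloxy)-5-(2-methylbut-3-en-2-yl)-3-(3-methylbut-2-enyl)phenyl]-N-methoxy-N-methylacetamide | CON(C)C(=O)Cc1cc(C(C)(C)C=C)c(O[Si](C)(C)C(C)(C)C)c(CC=C(C)C)c1O[Si](C)(C)C(C)(C)C | intermediate
13 | phloroglucinol | Oc1cc(O)cc(O)c1 | starting material
14 | 1,3,5-tris(methoxymethoxy)benzene | COCOc1cc(OCOC)cc(OCOC)c1 | intermediate
15 | 2-lithio-1,3,5-tris(methoxymethoxy)benzene (not isolated) | [Li]c1c(OCOC)cc(OCOC)cc1OCOC | intermediate
16 | 2-[2,4-bis(tert-butyldimethylsilyloxy)-5-(2-methylbut-3-en-2-yl)-3-(3-methylbut-2-enyl)phenyl]-1-[2,4,6-tris(methoxymethoxy)phenyl]ethanone | COCOc1cc(OCOC)c(C(=O)Cc2cc(C(C)(C)C=C)c(O[Si](C)(C)C(C)(C)C)c(CC=C(C)C)c2O[Si](C)(C)C(C)(C)C)c(OCOC)c1 | intermediate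
17 | 2-diazo-2-[2,4-bis(tert-butyldimethylsilyloxy)-5-(2-methylbut-3-en-2-yl)-3-(3-methylbut-2-enyl)phenyl]-1-[2,4,6-tris(methoxymethoxy)phenyl]ethanone | COCOc1cc(OCOC)c(C(=O)C(=[N+]=[N-])c2cc(C(C)(C)C=C)c(O[Si](C)(C)C(C)(C)C)c(CC=C(C)C)c2O[Si](C)(C)C(C)(C)C)c(OCOC)c1 | intermediate
18 | 3-[2,4-bis(tert-butyldimethylsilyloxy)-5-(2-methylbut-3-en-2-yl)-3-(3-methylbut-2-enyl)phenyl]-2-methoxy-5,7-bis(methoxymethoxy)chroman-4-one (racemic diastereomer mixture; not isolated) | COC1Oc2cc(OCOC)cc(OCOC)c2C(=O)C1c1cc(C(C)(C)C=C)c(O[Si](C)(C)C(C)(C)C)c(CC=C(C)C)c1O[Si](C)(C)C(C)(C)C | intermediate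
19 | 3-[2,4-bis(tert-butyldimethylsilyloxy)-5-(2-methylbut-3-en-2-yl)-3-(3-methylbut-2-enyl)phenyl]-5,7-bis(methoxymethoxy)chromen-4-one | C=CC(C)(C)c1cc(-c2coc3cc(OCOC)cc(OCOC)c3c2=O)c(O[Si](C)(C)C(C)(C)C)c(CC=C(C)C)c1O[Si](C)(C)C(C)(C)C | intermediate
20 | 3-[2,4-bis(tert-butyldimethylsilyloxy)-5-(2-methylbut-3-en-2-yl)-3-(3-methylbut-2-enyl)phenyl]-5,7-dihydroxychromen-4-one | C=CC(C)(C)c1cc(-c2coc3cc(O)cc(O)c3c2=O)c(O[Si](C)(C)C(C)(C)C)c(CC=C(C)C)c1O[Si](C)(C)C(C)(C)C | intermediate
21 | 3-[2,4-dihydroxy-5-(2-methylbut-3-en-2-yl)-3-(3-methylbut-2-enyl)phenyl]-5,7-dihydroxychromen-4-one | C=CC(C)(C)c1cc(-c2coc3cc(O)cc(O)c3c2=O)c(O)c(CC=C(C)C)c1O | target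

**Step count**
Total: 13 steps. Longest linear sequence: 12 steps (steps 1–7 and 9–13, from 1); step 8 is the one-step side branch for ring A.

**Steps most likely to fail**

1. Step 11. The carbene may be captured by the lone pair of O1 (oxonium ylide, then 1,2-shift of the methoxymethyl group) or undergo Wolff rearrangement faster than it inserts into the acetal C–H bond. Fallback with known chemistry, setting out from 16: dilute HCl in MeOH at 0 °C removes one of the two equivalent MOM ethers ortho to the ketone, the chelated phenol so formed protecting the second, to give 1-[2-hydroxy-4,6-bis(methoxymethoxy)phenyl]-2-[2,4-bis(tert-butyldimethylsilyloxy)-5-(2-methylbut-3-en-2-yl)-3-(3-methylbut-2-enyl)phenyl]ethanone F1. Heating F1 with N,N-dimethylformamide dimethyl acetal in toluene at 90 °C condenses the one-carbon unit at the methylene to give the enaminone F2, whose phenol adds to the enamine carbon and expels dimethylamine. This is the classical deoxybenzoin closure of isoflavones, with C2 coming from the formamide acetal, and it comes back to the route at 19.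

2. Step 5. The tertiary allyl group may be lost as isoprene before it migrates, or the hotter second shift may be diverted into abnormal Claisen rearrangement, ring closure onto the new phenol, or ether cleavage. Fallback, setting out from 2: N-bromosuccinimide in MeCN at 0 °C brominates C5, para to the 2-OH, to give methyl 2-(5-bromo-2,4-dihydroxyphenyl)acetate F3. Compound 5 with DBU and catalytic CuCl2 alkylates the more acidic 4-OH next to bromine to give methyl 2-[5-bromo-2-hydroxy-4-(2-methylbut-3-yn-2-yloxy)phenyl]acetate F4. Semihydrogenation over Pd/CaCO3 poisoned with Pb(OAc)2 gives methyl 2-[5-bromo-2-hydroxy-4-(2-methylbut-3-en-2-yloxy)phenyl]acetate F5. At 130 °C in PhNEt2 the Claisen shift can only go to C3, bromine blocking C5, to give methyl 2-[5-bromo-2,4-dihydroxy-3-(3-methylbut-2-enyl)phenyl]acetate F6. A Suzuki–Miyaura coupling of F6 with 4,4,5,5-tetramethyl-2-(3-methylbut-2-enyl)-1,3,2-dioxaborolane then puts the 1,1-dimethylallyl group on C5 and comes back to the route at 10. It uses zerovalent palladium from Pd(OAc)2 and a bulky biaryl dialkylphosphine chosen for the branched product, with K3PO4 in aqueous THF. The high-temperature sigmatropic shift is thus replaced by a cross-coupling and the selective O-prenylation of step 2 is no longer needed.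

3. Step 9. The basic aryllithium may take a proton from the methylene of the amide (enolisation) instead of adding to the carbonyl, returning the starting materials on work-up. Fallback, setting out from 12: i-Bu2AlH in THF at −78 °C reduces the Weinreb amide to 2-[2,4-bis(tert-butyldimethylsilyloxy)-5-(2-methylbut-3-en-2-yl)-3-(3-methylbut-2-enyl)phenyl]acetaldehyde F7. The organocerium reagent made from 15 and anhydrous CeCl3, far less basic than the lithium compound, adds to F7 at −78 °C to give the racemic carbinol 2-[2,4-bis(tert-butyldimethylsilyloxy)-5-(2-methylbut-3-en-2-yl)-3-(3-methylbut-2-enyl)phenyl]-1-[2,4,6-tris(methoxymethoxy)phenyl]ethanol F8. Dess–Martin periodinane oxidises F8 to the ketone and comes back to the route at 16.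

**Further compounds**
F1 | step 11 | 1-[2-hydroxy-4,6-bis(methoxymethoxy)phenyl]-2-[2,4-bis(tert-butyldimethylsilyloxy)-5-(2-methylbut-3-en-2-yl)-3-(3-methylbut-2-enyl)phenyl]ethanone | COCOc1cc(O)c(C(=O)Cc2cc(C(C)(C)C=C)c(O[Si](C)(C)C(C)(C)C)c(CC=C(C)C)c2O[Si](C)(C)C(C)(C)C)c(OCOC)c1
F2 | step 11 | 3-(dimethylamino)-1-[2-hydroxy-4,6-bis(methoxymethoxy)phenyl]-2-[2,4-bis(tert-butyldimethylsilyloxy)-5-(2-methylbut-3-en-2-yl)-3-(3-methylbut-2-enyl)phenyl]prop-2-en-1-one (alkene geometry not defined and of no consequence) | CN(C)C=C(C(=O)c1c(O)cc(OCOC)cc1OCOC)c1cc(C(C)(C)C=C)c(O[Si](C)(C)C(C)(C)C)c(CC=C(C)C)c1O[Si](C)(C)C(C)(C)C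
F3 | step 5 | methyl 2-(5-bromo-2,4-dihydroxyphenyl)acetate | COC(=O)Cc1cc(Br)c(O)cc1O
F4 | step 5 | methyl 2-[5-bromo-2-hydroxy-4-(2-methylbut-3-yn-2-yloxy)phenyl]acetate | COC(=O)Cc1cc(Br)c(OC(C)(C)C#C)cc1O
F5 | step 5 | methyl 2-[5-bromo-2-hydroxy-4-(2-methylbut-3-en-2-yloxy)phenyl]acetate | COC(=O)Cc1cc(Br)c(OC(C)(C)C=C)cc1O
F6 | step 5 | methyl 2-[5-bromo-2,4-dihydroxy-3-(3-methylbut-2-enyl)phenyl]acetate | COC(=O)Cc1cc(Br)c(O)c(CC=C(C)C)c1O
F7 | step 9 | 2-[2,4-bis(tert-butyldimethylsilyloxy)-5-(2-methylbut-3-en-2-yl)-3-(3-methylbut-2-enyl)phenyl]acetaldehyde | O=CCc1cc(C(C)(C)C=C)c(O[Si](C)(C)C(C)(C)C)c(CC=C(C)C)c1O[Si](C)(C)C(C)(C)C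
F8 | step 9 | 2-[2,4-bis(tert-butyldimethylsilyloxy)-5-(2-methylbut-3-en-2-yl)-3-(3-methylbut-2-enyl)phenyl]-1-[2,4,6-tris(methoxymethoxy)phenyl]ethanol (racemic) | COCOc1cc(OCOC)c(C(O)Cc2cc(C(C)(C)C=C)c(O[Si](C)(C)C(C)(C)C)c(CC=C(C)C)c2O[Si](C)(C)C(C)(C)C)c(OCOC)c1
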